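**Strategy.** The quinone ring is cut at C1–C6 and C3–C4 (C1 carbonyl, C2 hydroxyl, C3 henicosyl-bearing carbon, C4 carbonyl, C5 methoxy carbon, C6 CH). C4–C5–C6 is then a 2-methoxyacrylate and C1–C2–C3, together with the side chain, an alkylglyoxal. Because acrylate β-carbon C6 must bond to carbonyl carbon C1, C1 is made nucleophilic by a carbene catalyst. One flask operation (Stetter addition, then methoxide-driven Claisen closure and aromatisation) forms the six-membered ring with all four oxygens in place, as the hydroquinone of the target. The precursor is water-free 2-oxotetracosanal, made in two steps from 1-bromodocosane; one mild oxidation finishes the synthesis.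

Key step: step 3

Remark on the chemistry: 1-bromodocosane, 1-(diethoxyacetyl)piperidine and methyl 2-methoxyacrylate are assumed to be purchasable. The C5 centre of intermediates 7 and 8 is racemic and vanishes on aromatisation; the target has no stereocentre.

**Step 1**
Reactants: 1 1-bromodocosane; 2 1-(diethoxyacetyl)piperidine (2,2-diethoxy-1-(piperidin-1-yl)ethan-1-one)
Product: 4 1,1-diethoxytetracosan-2-one, via docosylmagnesium bromide 3 (not isolated)
Conditions: Mg, I2 (cat.), THF, 55 °C; then 2, 0 °C → rt; cold 1 M aq. HCl
Reagents that add atoms: none
Why: Grignard formation followed by acylation with an N,N-dialkyl dialkoxyacetamide, in which the magnesium-chelated tetrahedral adduct persists until the acidic quench and so prevents a second addition (ketone synthesis of the Weinreb type).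

**Step 2**
Reactants: 4 1,1-diethoxytetracosan-2-one
Product: 5 2-oxotetracosanal
Conditions: 2 M aq. HCl/1,4-dioxane (1:4), 70 °C, N2; then toluene, Dean–Stark; used at once
Reagents that add atoms: water, O
Why: Acid-catalysed acetal hydrolysis, slowed by the neighbouring ketone and therefore run warm, followed by azeotropic drying so that the aldehyde is delivered as the free glyoxal and not as its hydrate, which would feed the carbene catalyst into the competing internal redox path to the 2-hydroxy acid.

**Step 3**
Reactants: 5 2-oxotetracosanal; 6 methyl 2-methoxyacrylate
Product: 9 3-henicosyl-5-methoxybenzene-1,2,4-triol, via diketo ester 7 (not isolated), via cyclohexanetrione 8 (not isolated)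
Conditions: 5 added slowly to 6 (3 equiv), 2-(pentafluorophenyl)-6,7-dihydro-5H-pyrrolo[2,1-c][1,2,4]triazol-2-ium tetrafluoroborate (20 mol %), i-Pr2NEt (30 mol %), 4 Å MS, THF, 45 °C, Ar; volatiles removed; then NaOMe (5 equiv), degassed MeOH/THF, 0 → 50 °C; AcOH, degassed aq. Na2S2O4 wash
Reagents that add atoms: none
Why: Proposed new method: the triazolylidene adds to aldehyde carbon C1 of 5, the resulting Breslow intermediate attacks C6 of 6 as an acyl anion, and protonation at C5 with release of the carbene gives diketo ester 7; methoxide then generates the C3 enolate, which attacks ester carbon C4 and expels methoxide to give trione 8, whose enolisation to the aromatic triolate is irreversible. The closest known reaction types are the intermolecular Stetter addition of aldehydes to 2-amidoacrylates and of glyoxamides to activated alkenes for the C1–C6 bond, and the Dieckmann-type closure of 5-oxo esters to cyclohexane-1,3-diones, together with the base-induced self-condensation of 2-oxoalkanoates to dihydroxybenzoquinones, for the C3–C4 bond. The single ring closes in the 6-(enolendo)-exo-trig mode. The C5 centre of 7 and 8 forms without control and is erased on aromatisation, so nothing stereochemical has to be secured. The step needs aldehyde-over-ketone selectivity at the carbene stage, which the much higher electrophilicity of C1 provides, and it needs the acyl anion path to beat the internal redox of the glyoxal adduct, which is why 5 is dry, protic additives are absent and 5 is added slowly to excess 6. Loss of the C5 methoxy by E1cB is made harmless by closing in NaOMe/MeOH, where ester exchange is degenerate and eliminated methanol can add back at C5 until the aromatising closure drains every equilibrium.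

**Step 4**
Reactants: 9 3-henicosyl-5-methoxybenzene-1,2,4-triol
Product: 10 3-henicosyl-2-hydroxy-5-methoxy-1,4-benzoquinone (target)
Conditions: FeCl3 (2.2 equiv), THF/H2O, 0 °C → rt; dilute aq. HCl wash
Reagents that add atoms: none
Why: Two-electron oxidation of a 1,2,4-trihydroxybenzene by FeCl3, the classical way from hydroxyhydroquinones to 2-hydroxy-1,4-benzoquinones, removes the hydroxyl hydrogens at C1 and C4 to give the para-quinone tautomer and should leave the C2 hydroxyl and the C5 methoxy untouched.

**Compound list**
1 | 1-bromodocosane | CCCCCCCCCCCCCCCCCCCCCCBr | starting material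
2 | 1-(diethoxyacetyl)piperidine (2,2-diethoxy-1-(piperidin-1-yl)ethan-1-one) | CCOC(OCC)C(=O)N1CCCCC1 | starting material
3 | docosylmagnesium bromide | CCCCCCCCCCCCCCCCCCCCCC[Mg]Br | intermediate (not isolated)
4 | 1,1-diethoxytetracosan-2-one | CCCCCCCCCCCCCCCCCCCCCCC(=O)C(OCC)OCC | intermediate
5 | 2-oxotetracosanal | CCCCCCCCCCCCCCCCCCCCCCC(=O)C=O | intermediate
6 | methyl 2-methoxyacrylate (methyl 2-methoxyprop-2-enoate) | C=C(OC)C(=O)OC | starting material
7 | methyl 2-methoxy-4,5-dioxoheptacosanoate (racemic) | CCCCCCCCCCCCCCCCCCCCCCC(=O)C(=O)CC(OC)C(=O)OC | intermediate (not isolated)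
8 | 3-henicosyl-5-methoxycyclohexane-1,2,4-trione (stereoisomer mixture) | CCCCCCCCCCCCCCCCCCCCCC1C(=O)C(=O)CC(OC)C1=O | intermediate (not isolated)
9 | 3-henicosyl-5-methoxybenzene-1,2,4-triol | CCCCCCCCCCCCCCCCCCCCCc1c(O)c(O)cc(OC)c1O | intermediate
10 | 3-henicosyl-2-hydroxy-5-methoxycyclohexa-2,5-diene-1,4-dione | CCCCCCCCCCCCCCCCCCCCCC1=C(O)C(=O)C=C(OC)C1=O | target

Total step count: 4. Longest linear sequence: 4 steps (1 → 4 → 5 → 9 → 10).

**Steps most likely to fail**

Step 3. The carbene adduct of the glyoxal may undergo internal redox or self-acyloin condensation faster than it adds to the electron-rich, α-substituted acrylate. The C5 methoxy may also be lost by E1cB before the ring closes. The fallback sets out from 1 and returns to the route at 7, using known reactions only. 1-Bromodocosane 1 alkylates lithium acetylide–ethylenediamine complex (DMSO, rt) to give tetracos-1-yne F1. Its lithium salt (n-BuLi, then BF3·OEt2, THF, −78 °C) opens racemic methyl oxirane-2-carboxylate at the CH2 terminus to give methyl 2-hydroxyheptacos-4-ynoate F2. O-Methylation (MeI, Ag2O, MeCN) gives methyl 2-methoxyheptacos-4-ynoate F3. Buffered permanganate (KMnO4, NaHCO3, MgSO4, acetone/H2O), the standard conversion of long-chain dialkylalkynes into 1,2-diketones, gives diketo ester 7, now isolated. Compound 7 is then closed with NaOMe/MeOH as in the second stage of step 3, an ordinary Dieckmann-type condensation, to give 9. This path avoids both the carbene and the conjugate addition.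

Step 2. Hydrolysis of the keto acetal may stall, or the enolisable ketoaldehyde may self-condense in hot acid and during dehydration. The fallback sets out from 3 and returns at 5. Docosylmagnesium bromide 3 is added to (E)-N-methoxy-N-methylcinnamamide (THF, 0 °C; dilute HCl quench) to give (E)-1-phenylpentacos-1-en-3-one F4. Ozonolysis (O3, CH2Cl2, −78 °C; then Me2S) cleaves the styryl double bond and should deliver 5 directly in water-free, acid-free form; the benzaldehyde co-product is removed under vacuum.

Step 4. Over-oxidation or oxidative coupling at C6 may occur, the C5 methoxy (a vinylogous ester) may hydrolyse in the acidic iron medium, and iron chelation may hamper isolation; the free triol may also degrade in air before it is oxidised cleanly. The fallback sets out from 9 and returns at 10. The crude triol 9 is acetylated at once (Ac2O, pyridine, DMAP) to the air-stable 3-henicosyl-5-methoxybenzene-1,2,4-triyl triacetate F5, which is purified by chromatography. Methanolysis under air (K2CO3, MeOH, O2 balloon; then dilute HCl) removes the acetates and lets the liberated triolate autoxidise in the same flask to 10, so no metal oxidant and no handling of free 9 is needed.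

**Further compounds**
F1 | step 3 | tetracos-1-yne | CCCCCCCCCCCCCCCCCCCCCCC#C
F2 | step 3 | methyl 2-hydroxyheptacos-4-ynoate (racemic) | CCCCCCCCCCCCCCCCCCCCCCC#CCC(O)C(=O)OC
F3 | step 3 | methyl 2-methoxyheptacos-4-ynoate (racemic) | CCCCCCCCCCCCCCCCCCCCCCC#CCC(OC)C(=O)OC
F4 | step 2 | (E)-1-phenylpentacos-1-en-3-one | CCCCCCCCCCCCCCCCCCCCCCC(=O)/C=C/c1ccccc1
F5 | step 4 | 3-henicosyl-5-methoxybenzene-1,2,4-triyl triacetate | CCCCCCCCCCCCCCCCCCCCCc1c(OC(C)=O)c(OC(C)=O)cc(OC)c1OC(C)=O
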